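**Retrosynthetic overview**

1. Rings: A = enal-bearing arene, B = trans-dioxane fused to A, C = central arene, D = cis-dioxane fused to C, E = catechol. End game: Wittig two-carbon homologation of the ring A aldehyde, then desilylation and a neutral deallylation of ring E.
2. Ring B (formed second, step 11): tandem oxirane opening/SNAr between 4-fluoro-3-hydroxybenzaldehyde (ring A) and a cis-glycidyl silyl ether grown from the ring C aldehyde by Z-olefination, salen-manganese epoxidation and NaBH4 reduction.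
3. Ring D (formed first, step 6): one-pot annulation of 3,4-dihydroxybenzaldehyde (ring C) with the cis-3-aryl-2-(chloromethyl)oxirane 6 (ring E). The ArO–CH(Ar) bond forms first; the ArO–CH(CH2OH) bond then closes the ring through a relayed terminal oxirane, a strained ring that is not in the target.
4. Enabling feature: ring C is a catechol whose two oxygens are told apart by its formyl carbon (the later C-3 substituent carbon of ring B). The O para to it is the only one ionised by weak base and ends on CH(Ar) of ring D; the neighbouring O, meta to it, then lies five atoms from the oxirane carbon that becomes CH(CH2OH), set up for 6-exo closure.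
5. Stereo logic: each dioxane ring is the net addition of two aryl oxygens across a Z-cinnamate. Two inversions (ring D) give the 2,3-cis ring; one inversion plus one retention (ring B) gives the 2,3-trans ring.

Key step: step 6

Remark: (salen)MnCl denotes [N,N'-bis(3,5-di-tert-butylsalicylidene)-1,2-cyclohexanediaminato]manganese chloride, a complex of trivalent manganese, used as its (S,S) or (R,R) enantiomer; allyl = prop-2-en-1-yl.

**Route**

Step 1
Reactants: 1 3,4-dihydroxybenzaldehyde
Product: 2 3,4-bis(allyloxy)benzaldehyde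
Conditions: allyl bromide (2.5 equiv), K2CO3, DMF, 60 °C
Reagents that add atoms: allyl bromide, C=CCBr
Why: Williamson etherification of both phenols; the allyl ethers should survive every later basic, hydride and oxidative step and can leave at the end under neutral catalysis by zerovalent palladium.

Step 2
Reactants: 2 3,4-bis(allyloxy)benzaldehyde
Product: 3 ethyl (Z)-3-[3,4-bis(allyloxy)phenyl]prop-2-enoate
Conditions: (2-MeC6H4O)2P(O)CH2CO2Et, NaI, DBU, THF, −78 to 0 °C
Reagents that add atoms: ethyl 2-[bis(2-methylphenoxy)phosphoryl]acetate, CCOC(=O)CP(=O)(Oc1ccccc1C)Oc1ccccc1C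
Why: Z-selective Horner–Wadsworth–Emmons olefination (Ando variant), in which the electron-poor diaryl phosphonate makes the oxaphosphetane collapse fast so that the kinetic Z-cinnamate should result from an aryl aldehyde.

Step 3
Reactants: 3 ethyl (Z)-3-[3,4-bis(allyloxy)phenyl]prop-2-enoate
Product: 4 ethyl (2S,3S)-3-[3,4-bis(allyloxy)phenyl]oxirane-2-carboxylate (cis)
Conditions: NaOCl (aq., pH 11.3), (S,S)-(salen)MnCl (5 mol%), 4-phenylpyridine N-oxide, CH2Cl2, 4 °C
Reagents that add atoms: sodium hypochlorite, [Na+].[O-]Cl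
Why: Jacobsen–Katsuki epoxidation, for which cis-cinnamate esters are privileged substrates; the (S,S) ligand should direct oxygen transfer to the face that gives the cis-(2S,3S)-glycidate, so both future ring D stereocenters are set under catalyst control.

Step 4
Reactants: 4 ethyl (2S,3S)-3-[3,4-bis(allyloxy)phenyl]oxirane-2-carboxylate
Product: 5 [(2R,3S)-3-[3,4-bis(allyloxy)phenyl]oxiran-2-yl]methanol (cis)
Conditions: NaBH4, EtOH, 0 °C
Reagents that add atoms: none
Why: chemoselective borohydride reduction of a glycidic ester, which the alpha-oxygen activates, to the epoxy alcohol without opening the oxirane; no stereocenter is touched (the C-2 descriptor changes by priority only).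

Step 5
Reactants: 5 [(2R,3S)-3-[3,4-bis(allyloxy)phenyl]oxiran-2-yl]methanol
Product: 6 (2S,3S)-2-(chloromethyl)-3-[3,4-bis(allyloxy)phenyl]oxirane (cis)
Conditions: PPh3, CCl4, NaHCO3, 60 °C
Reagents that add atoms: carbon tetrachloride, ClC(Cl)(Cl)Cl
Why: Appel chlorination of the primary alcohol under buffered conditions, a standard conversion of 2,3-epoxy alcohols into epoxy chlorides that leaves both oxirane carbons untouched.

Step 6
Reactants: 6 (2S,3S)-2-(chloromethyl)-3-[3,4-bis(allyloxy)phenyl]oxirane; 1 3,4-dihydroxybenzaldehyde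
Product: 9 (2R,3S)-2-[3,4-bis(allyloxy)phenyl]-3-(hydroxymethyl)-2,3-dihydro-1,4-benzodioxine-6-carbaldehyde, via chlorohydrin ether 7 (not isolated), via aryloxy oxirane 8 (not isolated)
Conditions: 1 (1.5 equiv), K2CO3 (0.5 equiv), DMF, 60 °C; then K2CO3 (3 equiv), MeOH, 40 °C
Reagents that add atoms: none
Why: Proposed new method: the 4-phenoxide of 1 (the only OH ionised by sub-stoichiometric carbonate, because it is para to the formyl group) should open the oxirane of 6 at the benzylic carbon by SN2 with inversion to give chlorohydrin 7, methanolic carbonate then closes the alkoxide onto CH2Cl (3-exo-tet) to the terminal oxirane 8, and the ortho phenoxide opens 8 at its inner carbon, forming the ArO–CH(CH2OH) bond and releasing the CH2OH group. The closest known reactions are the catechol–epichlorohydrin annulation to 2-(hydroxymethyl)-1,4-benzodioxanes and the benzylic opening of 3-aryl glycidyl derivatives by phenoxides; new is their merger on a 3-aryl-substituted oxiranylmethyl chloride. Ring D closes in the 6-exo-tet mode, driven by the strain of the temporary terminal oxirane. Both new stereocenters are substrate-controlled and stereospecific: each oxirane carbon of 6 is inverted once, so the two aryl oxygens add syn across the former Z-alkene and the 2,3-cis ring (2R,3S) should result, which an equilibrating closure at the benzylic carbon would not give. Three selectivities are needed: O-4 before O-3 (secured by the acidity gap set by the para-formyl group and by keeping 1 in excess so that 7 stays protonated), benzylic oxirane carbon before CH2Cl (secured by the electron-rich aryl group that loosens the benzylic C–O bond and by the low SN2 reactivity of a beta-oxygenated primary chloride), and 6-exo opening of 8 before 7-ring formation (secured by the protic carbonate stage, which turns 7 into 8 faster than phenoxide displaces chloride, and by the exo preference of oxirane openings).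

Step 7
Reactants: 9 (2R,3S)-2-[3,4-bis(allyloxy)phenyl]-3-(hydroxymethyl)-2,3-dihydro-1,4-benzodioxine-6-carbaldehyde
Product: 10 ethyl (Z)-3-[(2R,3S)-2-[3,4-bis(allyloxy)phenyl]-3-(hydroxymethyl)-2,3-dihydro-1,4-benzodioxin-6-yl]prop-2-enoate
Conditions: (2-MeC6H4O)2P(O)CH2CO2Et, NaI, DBU, THF, −78 to 0 °C
Reagents that add atoms: ethyl 2-[bis(2-methylphenoxy)phosphoryl]acetate, CCOC(=O)CP(=O)(Oc1ccccc1C)Oc1ccccc1C
Why: the same Z-selective Horner–Wadsworth–Emmons olefination, whose amidine base does not deprotonate the free primary alcohol, so no protection is needed here.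

Step 8
Reactants: 10 ethyl (Z)-3-[(2R,3S)-2-[3,4-bis(allyloxy)phenyl]-3-(hydroxymethyl)-2,3-dihydro-1,4-benzodioxin-6-yl]prop-2-enoate
Product: 11 ethyl (2R,3R)-3-[(2R,3S)-2-[3,4-bis(allyloxy)phenyl]-3-(hydroxymethyl)-2,3-dihydro-1,4-benzodioxin-6-yl]oxirane-2-carboxylate (cis oxirane)
Conditions: NaOCl (aq., pH 11.3), (R,R)-(salen)MnCl (5 mol%), 4-phenylpyridine N-oxide, CH2Cl2, 4 °C
Reagents that add atoms: sodium hypochlorite, [Na+].[O-]Cl
Why: Jacobsen–Katsuki epoxidation with the enantiomeric ligand, which should give the cis-(2R,3R)-glycidate under catalyst control because the ring D stereocenters are remote, any minor isomer being a separable diastereomer.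

Step 9
Reactants: 11 ethyl (2R,3R)-3-[(2R,3S)-2-[3,4-bis(allyloxy)phenyl]-3-(hydroxymethyl)-2,3-dihydro-1,4-benzodioxin-6-yl]oxirane-2-carboxylate
Product: 12 [(2S,3R)-3-[(2R,3S)-2-[3,4-bis(allyloxy)phenyl]-3-(hydroxymethyl)-2,3-dihydro-1,4-benzodioxin-6-yl]oxiran-2-yl]methanol
Conditions: NaBH4, EtOH, 0 °C
Reagents that add atoms: none
Why: chemoselective borohydride reduction of the glycidic ester to the epoxy alcohol as in step 4, with no stereocenter touched.

Step 10
Reactants: 12 [(2S,3R)-3-[(2R,3S)-2-[3,4-bis(allyloxy)phenyl]-3-(hydroxymethyl)-2,3-dihydro-1,4-benzodioxin-6-yl]oxiran-2-yl]methanol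
Product: 13 bis(triisopropylsilyl) ether of 12 (both primary OH groups silylated)
Conditions: i-Pr3SiCl (2.5 equiv), imidazole, DMF, rt
Reagents that add atoms: chlorotriisopropylsilane, CC(C)[Si](Cl)(C(C)C)C(C)C
Why: silylation of both primary alcohols removes the competing alkoxides for step 11, the triisopropylsilyl group being chosen because it resists oxygen-to-oxygen migration.

Step 11
Reactants: 13 bis(triisopropylsilyl) ether of 12; 14 4-fluoro-3-hydroxybenzaldehyde
Product: 16 (2S,3S)-3-[(2R,3S)-2-[3,4-bis(allyloxy)phenyl]-3-{[(triisopropylsilyl)oxy]methyl}-2,3-dihydro-1,4-benzodioxin-6-yl]-2-{[(triisopropylsilyl)oxy]methyl}-2,3-dihydro-1,4-benzodioxine-6-carbaldehyde, via fluoro alkoxide 15 (not isolated)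
Conditions: 14 (1.1 equiv), NaH (1.1 equiv), DMF, 0 °C; then 13, 70 °C
Reagents that add atoms: none
Why: tandem SN2/SNAr annulation in which the sodium phenoxide of 14 should open the oxirane at the benzylic carbon with inversion (setting C-3 of ring B as S) and the alkoxide released at the neighbouring carbon, whose S configuration comes unchanged from the epoxidation, displaces the fluoride para to the formyl group through a Meisenheimer adduct (6-exo-trig), so one inversion plus one retention on a cis-oxirane gives the trans ring.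

Step 12
Reactants: 16 the bis-silylated pentacyclic aldehyde
Product: 17 (E)-3-[(2S,3S)-3-[(2R,3S)-2-[3,4-bis(allyloxy)phenyl]-3-{[(triisopropylsilyl)oxy]methyl}-2,3-dihydro-1,4-benzodioxin-6-yl]-2-{[(triisopropylsilyl)oxy]methyl}-2,3-dihydro-1,4-benzodioxin-6-yl]prop-2-enal
Conditions: Ph3P=CHCHO (1.5 equiv), toluene, 80 °C
Reagents that add atoms: (triphenylphosphoranylidene)acetaldehyde, O=CC=P(c1ccccc1)(c1ccccc1)c1ccccc1
Why: Wittig olefination with a stabilized formyl ylide, which should give the E-enal directly from the aryl aldehyde.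

Step 13
Reactants: 17 the bis-silylated enal
Product: 18 (E)-3-[(2S,3S)-3-[(2R,3S)-2-[3,4-bis(allyloxy)phenyl]-3-(hydroxymethyl)-2,3-dihydro-1,4-benzodioxin-6-yl]-2-(hydroxymethyl)-2,3-dihydro-1,4-benzodioxin-6-yl]prop-2-enal
Conditions: HF·pyridine, pyridine, THF, 0 °C to rt
Reagents that add atoms: none
Why: fluoride-driven cleavage of the two primary silyl ethers under buffered conditions that should leave the enal, the allyl ethers and both dioxane rings untouched.

Step 14
Reactants: 18 the bis-allyl enal diol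
Product: 19 (E)-3-[(2S,3S)-3-[(2R,3S)-2-(3,4-dihydroxyphenyl)-3-(hydroxymethyl)-2,3-dihydro-1,4-benzodioxin-6-yl]-2-(hydroxymethyl)-2,3-dihydro-1,4-benzodioxin-6-yl]prop-2-enal (target)
Conditions: Pd(PPh3)4 (5 mol%), PhNHMe (6 equiv), THF, rt, degassed
Reagents that add atoms: none
Why: Tsuji–Trost-type deallylation in which zerovalent palladium ionises the aryl allyl ethers and N-methylaniline traps the allyl groups as a neutral amine, so the catechol is freed without the base or acid that could open cis-ring D through a quinone methide and epimerise it.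

**Compound list**

1 | 3,4-dihydroxybenzaldehyde | O=Cc1ccc(O)c(O)c1 | starting material
2 | 3,4-bis(allyloxy)benzaldehyde | O=Cc1ccc(OCC=C)c(OCC=C)c1 | intermediate
3 | ethyl (Z)-3-[3,4-bis(allyloxy)phenyl]prop-2-enoate | CCOC(=O)/C=C\c1ccc(OCC=C)c(OCC=C)c1 | intermediate
4 | ethyl (2S,3S)-3-[3,4-bis(allyloxy)phenyl]oxirane-2-carboxylate (cis) | CCOC(=O)[C@H]1O[C@H]1c1ccc(OCC=C)c(OCC=C)c1 | intermediate
5 | [(2R,3S)-3-[3,4-bis(allyloxy)phenyl]oxiran-2-yl]methanol (cis) | OC[C@H]1O[C@H]1c1ccc(OCC=C)c(OCC=C)c1 | intermediate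
6 | (2S,3S)-2-(chloromethyl)-3-[3,4-bis(allyloxy)phenyl]oxirane (cis) | ClC[C@H]1O[C@H]1c1ccc(OCC=C)c(OCC=C)c1 | intermediate
7 | 4-{(1R,2S)-1-[3,4-bis(allyloxy)phenyl]-3-chloro-2-hydroxypropoxy}-3-hydroxybenzaldehyde | O=Cc1ccc(O[C@H](c2ccc(OCC=C)c(OCC=C)c2)[C@H](O)CCl)c(O)c1 | intermediate (not isolated)
8 | 4-{(R)-[3,4-bis(allyloxy)phenyl][(2R)-oxiran-2-yl]methoxy}-3-hydroxybenzaldehyde | O=Cc1ccc(O[C@H](c2ccc(OCC=C)c(OCC=C)c2)[C@H]2CO2)c(O)c1 | intermediate (not isolated)
9 | (2R,3S)-2-[3,4-bis(allyloxy)phenyl]-3-(hydroxymethyl)-2,3-dihydro-1,4-benzodioxine-6-carbaldehyde (cis) | O=Cc1ccc2c(c1)O[C@@H](CO)[C@@H](c1ccc(OCC=C)c(OCC=C)c1)O2 | intermediate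
10 | ethyl (Z)-3-[(2R,3S)-2-[3,4-bis(allyloxy)phenyl]-3-(hydroxymethyl)-2,3-dihydro-1,4-benzodioxin-6-yl]prop-2-enoate | CCOC(=O)/C=C\c1ccc2c(c1)O[C@@H](CO)[C@@H](c1ccc(OCC=C)c(OCC=C)c1)O2 | intermediate
11 | ethyl (2R,3R)-3-[(2R,3S)-2-[3,4-bis(allyloxy)phenyl]-3-(hydroxymethyl)-2,3-dihydro-1,4-benzodioxin-6-yl]oxirane-2-carboxylate | CCOC(=O)[C@@H]1O[C@@H]1c1ccc2c(c1)O[C@@H](CO)[C@@H](c1ccc(OCC=C)c(OCC=C)c1)O2 | intermediate
12 | [(2S,3R)-3-[(2R,3S)-2-[3,4-bis(allyloxy)phenyl]-3-(hydroxymethyl)-2,3-dihydro-1,4-benzodioxin-6-yl]oxiran-2-yl]methanol | OC[C@@H]1O[C@@H]1c1ccc2c(c1)O[C@@H](CO)[C@@H](c1ccc(OCC=C)c(OCC=C)c1)O2 | intermediate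
13 | triisopropyl{[(2S,3R)-3-[(2R,3S)-2-[3,4-bis(allyloxy)phenyl]-3-{[(triisopropylsilyl)oxy]methyl}-2,3-dihydro-1,4-benzodioxin-6-yl]oxiran-2-yl]methoxy}silane | CC(C)[Si](OC[C@@H]1O[C@@H]1c1ccc2c(c1)O[C@@H](CO[Si](C(C)C)(C(C)C)C(C)C)[C@@H](c1ccc(OCC=C)c(OCC=C)c1)O2)(C(C)C)C(C)C | intermediate
14 | 4-fluoro-3-hydroxybenzaldehyde | O=Cc1ccc(F)c(O)c1 | starting material
15 | 4-fluoro-3-{(1S,2S)-1-[(2R,3S)-2-[3,4-bis(allyloxy)phenyl]-3-{[(triisopropylsilyl)oxy]methyl}-2,3-dihydro-1,4-benzodioxin-6-yl]-2-hydroxy-3-[(triisopropylsilyl)oxy]propoxy}benzaldehyde (formed as its sodium alkoxide) | O=Cc1ccc(F)c(c1)O[C@@H](c1ccc2c(c1)O[C@@H](CO[Si](C(C)C)(C(C)C)C(C)C)[C@@H](c1ccc(OCC=C)c(OCC=C)c1)O2)[C@H](CO[Si](C(C)C)(C(C)C)C(C)C)O | intermediate (not isolated)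
16 | (2S,3S)-3-[(2R,3S)-2-[3,4-bis(allyloxy)phenyl]-3-{[(triisopropylsilyl)oxy]methyl}-2,3-dihydro-1,4-benzodioxin-6-yl]-2-{[(triisopropylsilyl)oxy]methyl}-2,3-dihydro-1,4-benzodioxine-6-carbaldehyde | O=Cc1ccc2c(c1)O[C@@H](c1ccc3c(c1)O[C@@H](CO[Si](C(C)C)(C(C)C)C(C)C)[C@@H](c1ccc(OCC=C)c(OCC=C)c1)O3)[C@H](CO[Si](C(C)C)(C(C)C)C(C)C)O2 | intermediate
17 | (E)-3-[(2S,3S)-3-[(2R,3S)-2-[3,4-bis(allyloxy)phenyl]-3-{[(triisopropylsilyl)oxy]methyl}-2,3-dihydro-1,4-benzodioxin-6-yl]-2-{[(triisopropylsilyl)oxy]methyl}-2,3-dihydro-1,4-benzodioxin-6-yl]prop-2-enal | O=C/C=C/c1ccc2c(c1)O[C@@H](c1ccc3c(c1)O[C@@H](CO[Si](C(C)C)(C(C)C)C(C)C)[C@@H](c1ccc(OCC=C)c(OCC=C)c1)O3)[C@H](CO[Si](C(C)C)(C(C)C)C(C)C)O2 | intermediate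
18 | (E)-3-[(2S,3S)-3-[(2R,3S)-2-[3,4-bis(allyloxy)phenyl]-3-(hydroxymethyl)-2,3-dihydro-1,4-benzodioxin-6-yl]-2-(hydroxymethyl)-2,3-dihydro-1,4-benzodioxin-6-yl]prop-2-enal | O=C/C=C/c1ccc2c(c1)O[C@@H](c1ccc3c(c1)O[C@@H](CO)[C@@H](c1ccc(OCC=C)c(OCC=C)c1)O3)[C@H](CO)O2 | intermediate
19 | (E)-3-[(2S,3S)-3-[(2R,3S)-2-(3,4-dihydroxyphenyl)-3-(hydroxymethyl)-2,3-dihydro-1,4-benzodioxin-6-yl]-2-(hydroxymethyl)-2,3-dihydro-1,4-benzodioxin-6-yl]prop-2-enal | O=C/C=C/c1ccc2c(c1)O[C@@H](c1ccc3c(c1)O[C@@H](CO)[C@@H](c1ccc(O)c(O)c1)O3)[C@H](CO)O2 | target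

**Count and risks**

Total step count: 14. Longest linear sequence: 14 steps (1 to 19); compound 14 and the second portion of 1 are purchased.

Steps most likely to fail:

1. Step 6 (Proposed new method). What may go wrong: the phenoxide may displace chloride at CH2Cl instead of opening the benzylic oxirane carbon, or a seven-membered ring may form by direct chloride displacement or 7-endo opening. Both give constitutional isomers. Partial ionisation at the benzylic carbon would also erode the cis fidelity. Fallback with known chemistry, from 5 back to 9: silylation of 5 (i-Pr3SiCl, imidazole, DMF) gives triisopropyl{[(2R,3S)-3-[3,4-bis(allyloxy)phenyl]oxiran-2-yl]methoxy}silane F1, which has no second electrophilic carbon. Opening of F1 by the 4-phenoxide of 1 (1 in excess, K2CO3 0.5 equiv, DMF, 70 °C), the known benzylic opening of 3-aryl glycidyl ethers by phenoxides, gives the phenol alcohol 4-{(1R,2R)-1-[3,4-bis(allyloxy)phenyl]-2-hydroxy-3-[(triisopropylsilyl)oxy]propoxy}-3-hydroxybenzaldehyde F2. Intramolecular Mitsunobu etherification (PPh3, diisopropyl azodicarboxylate, THF, 0 °C) closes the same ArO–CH bond with inversion to the silyl ether (2R,3S)-2-[3,4-bis(allyloxy)phenyl]-3-{[(triisopropylsilyl)oxy]methyl}-2,3-dihydro-1,4-benzodioxine-6-carbaldehyde F3. Bu4NF in THF at 0 °C then removes the silyl group and the route is rejoined at 9.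

2. Step 11. What may go wrong: the alkoxide of 15 may be consumed by 1,4-silyl migration from the neighbouring silyl ether or by re-closure to the oxirane faster than it adds to the fluoroarene, which leads to a seven-membered isomer or to no ring closure. Fallback, from 13 back to 16: 13 and purchased 4-bromo-3-hydroxybenzaldehyde (bromophenol in excess, K2CO3 0.5 equiv, DMF, 70 °C) give the isolated, protonated bromo alcohol 4-bromo-3-{(1S,2S)-1-[(2R,3S)-2-[3,4-bis(allyloxy)phenyl]-3-{[(triisopropylsilyl)oxy]methyl}-2,3-dihydro-1,4-benzodioxin-6-yl]-2-hydroxy-3-[(triisopropylsilyl)oxy]propoxy}benzaldehyde F4. A copper-catalysed intramolecular Ullmann etherification (CuI, 1,10-phenanthroline, Cs2CO3, toluene, 110 °C) then forms the aryl–oxygen bond with retention at carbon in a non-polar medium that keeps free alkoxide low, giving 16.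

3. Step 3. What may go wrong: oxygen transfer to the electron-rich Z-cinnamate may run stepwise, letting the radical intermediate rotate before ring closure, which gives trans-glycidate and lower enantiopurity. Fallback, from 3 back to 5: reduction of 3 with i-Bu2AlH (CH2Cl2, −78 °C) gives the Z-allylic alcohol (Z)-3-[3,4-bis(allyloxy)phenyl]prop-2-en-1-ol F5. Sharpless asymmetric epoxidation (Ti(OiPr)4, D-(−)-diisopropyl tartrate, t-BuOOH, 4 Å molecular sieves, CH2Cl2, −20 °C) is a concerted, stereospecific oxygen transfer and should give 5 directly.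

**Further compounds**

F1 | step 6 | triisopropyl{[(2R,3S)-3-[3,4-bis(allyloxy)phenyl]oxiran-2-yl]methoxy}silane | CC(C)[Si](OC[C@H]1O[C@H]1c1ccc(OCC=C)c(OCC=C)c1)(C(C)C)C(C)C
F2 | step 6 | 4-{(1R,2R)-1-[3,4-bis(allyloxy)phenyl]-2-hydroxy-3-[(triisopropylsilyl)oxy]propoxy}-3-hydroxybenzaldehyde | O=Cc1ccc(O[C@H](c2ccc(OCC=C)c(OCC=C)c2)[C@H](O)CO[Si](C(C)C)(C(C)C)C(C)C)c(O)c1
F3 | step 6 | (2R,3S)-2-[3,4-bis(allyloxy)phenyl]-3-{[(triisopropylsilyl)oxy]methyl}-2,3-dihydro-1,4-benzodioxine-6-carbaldehyde | O=Cc1ccc2c(c1)O[C@@H](CO[Si](C(C)C)(C(C)C)C(C)C)[C@@H](c1ccc(OCC=C)c(OCC=C)c1)O2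
F4 | step 11 | 4-bromo-3-{(1S,2S)-1-[(2R,3S)-2-[3,4-bis(allyloxy)phenyl]-3-{[(triisopropylsilyl)oxy]methyl}-2,3-dihydro-1,4-benzodioxin-6-yl]-2-hydroxy-3-[(triisopropylsilyl)oxy]propoxy}benzaldehyde | O=Cc1ccc(Br)c(c1)O[C@@H](c1ccc2c(c1)O[C@@H](CO[Si](C(C)C)(C(C)C)C(C)C)[C@@H](c1ccc(OCC=C)c(OCC=C)c1)O2)[C@H](CO[Si](C(C)C)(C(C)C)C(C)C)O
F5 | step 3 | (Z)-3-[3,4-bis(allyloxy)phenyl]prop-2-en-1-ol | OC/C=C\c1ccc(OCC=C)c(OCC=C)c1
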